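- Saturday's flask was slow: after 68 min it held 0.393 M of target from 1.00 M of starting material, and Friday's flask, with twice the catalyst, held 0.407 M at that time.

the same everywhere: coupling partner 3.00 M

| charge | starting material | catalyst | target | time |
|---|---|---|---|---|
| Saturday's | 1.00 M | 0.00200 M |  |  |
| Friday's | 1.00 M | 0.00400 M |  |  |
| Sunday's | 0.500 M | 0.00200 M |  |  |
| Wednesday's | 1.00 M | 0.00200 M | 0.500 M |  |
| Tuesday's | 1.00 M | 0.00200 M |  | 410 min |

| Saturday's run: time / min | Saturday's run: [target] / M | Friday's run: time / min | Friday's run: [target] / M | Sunday's run: time / min | Sunday's run: [target] / M | Wednesday's run: time / min | Wednesday's run: [target] / M |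
|---|---|---|---|---|---|---|---|
| 14 | 0.092 | 14 | 0.129 | 14 | 0.055 | 14 | 0.596 |
| 27 | 0.177 | 27 | 0.199 | 27 | 0.070 | 27 | 0.694 |
| 41 | 0.277 | 41 | 0.294 | 41 | 0.135 | 41 | 0.774 |
| 54 | 0.336 | 54 | 0.375 | 54 | 0.161 | 54 | 0.827 |
| 68 | 0.393 | 68 | 0.407 | 68 | 0.201 | 68 | 0.882 |

(each reading ± 0.01 M)

- Overall: starting material + coupling partner -> target, with catalyst as catalyst.
- Constant volume, constant temperature.
- A reading of a species includes what of it is bound.
- "The second partner" is coupling partner.
- An order is taken over about fifteen percent of the charge, up and down.

- the power of [catalyst] that the first rate follows, about the charge of the Saturday's run; measure it at two percent of starting material made into target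
- the power of [starting material] that the first rate follows, about the charge of the Saturday's run; measure it at two percent of starting material made into target (one fixed amount of target, the same in the runs compared)
- target in the Tuesday's run at 410 min, as a share of the starting material charged

- Sunday's run turned 40.2 % of its starting material by 68 min and Saturday's 39.3 %, so I measured progress in each run as minus the logarithm of the fraction of starting material left.
- My rule was this: if a rate is a part that ignores the catalyst plus a part proportional to it, doubling the catalyst adds one more catalysed part, so the ratio of the doubled rate to the first rate, less one, is the catalysed fraction of the first rate, and that fraction is also the power of catalyst at the first charge.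
- My first way to that fraction used the earliest pair of readings, at 14 min in Saturday's and Friday's runs, and gave 0.431.
- My second way used the latest pair, at 68 min, and gave 0.0467, which is smaller than the first, so the two ways parted.
- I trusted the early way less: the scatter of 0.01 M was 10.9 % of Saturday's earliest reading but 2.54 % of its latest, a larger share early.
- I then summed the measure over the paired readings of each run and took the ratio of the sums, less one, which gave 0.116, a value between the two ways.
- I called this reading the catalyst share, the fraction of Saturday's rate that a doubling of catalyst adds again, and I committed to it as my own value for the power of catalyst.
- The forecast gave 0.35 for that power, from 0.1 to 0.75, which is higher than my reckoning, with the words “This points to an order of about 0.2–0.4, implying saturation or an off-cycle catalyst reservoir.”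
- For the power of starting material the forecast gave 1, from 0.8 to 1.15, and for Tuesday's run it gave 91 %, from 82 % to 96 %.

- The flask gave 0.12 for the power of catalyst, 1.0 for the power of starting material, and target at 92.1 % of the starting material charged in Tuesday's run at 410 min.

    catalyst + starting material + coupling partner → target + catalyst (1.998 M⁻² min⁻¹)
    catalyst + coupling partner ⇌ idle catalyst-reagent complex, settled at all times (3.880 M⁻¹)
    starting material + coupling partner → target (0.002250 M⁻¹ min⁻¹)

- Where the same amount of target had been made, Friday's rate over Saturday's stood at 1.1.
- Dividing Saturday's time to half of the starting material charged, 98.4 min, by one plus the catalyst share 0.116 gave 88.2 min for Friday's run, whose own time to that point stood at 86.8 min.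

The earlier runs and the new flask stem from a simulated flask on assumed constants; noise was put on by code.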